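**Strategy.** The Z‑configured C1=C10 olefin stands 1,3 to C5 across the ten‑membered ring, so the ring is traced back to a cis‑fused decalin whose shared bond is C5–C10. A Grob fragmentation of the 5β‑hydroxy 1α‑mesylate 15 breaks that bond and in one operation delivers the cyclodecene ring, the Z olefin and the C5 ketone. The precursor, made from (S)‑Wieland–Miescher ketone, carries C2, C4 and C6 in the target configuration, C7 as a silyl ether (oxidised later for the butenolide) and C8 as the equatorial epimer, inverted near the end by Mitsunobu methacrylation. The ketone then becomes the trans‑4,5‑epoxide; an intramolecular Horner–Wadsworth–Emmons reaction closes the lactone.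

Key step: step 13

Conventions: target numbering throughout (ring carbons C1–C10, methyl on C10, lactone carbons C11–C13). In the decalins ring A = C1–C5 + C10, ring B = C5–C10, shared bond C5–C10; α/β = trans/cis to the C10 methyl. TBDPS = tert‑butyldiphenylsilyl, TBS = tert‑butyldimethylsilyl, TES = triethylsilyl, NAP = 2‑naphthylmethyl.

Design of the precursor:
- The oxygens that end as different esters are differentiated from the start (C2 NAP ether, C6 TES, C7 TBS, C8 TBDPS).
- C7 is a silyl ether, not a carbonyl or a ketal. A ketone would allow retro‑aldol cleavage from the C5 alkoxide, and a ketal flanked by two alkoxy carbons would need strong acid once the acid‑labile epoxide is in place.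
- The tertiary C4 hydroxyl stays free: it directs step 11 and closes the epoxide in step 15.
- C8 is set as the α epimer. This is what α'‑hydroxylation of the enone gives, and it is equatorial in the reactive chair–chair conformer (an 8β ether would be syn‑axial to both the C10 methyl and the C6 ether). It is inverted in step 24.

Assumption: methyl 2‑(dimethoxyphosphoryl)acrylate (21) and all reagents named under Conditions are taken as commercial.

Step 1
Reactants: 1 (S)-Wieland–Miescher ketone
Product: 2 1β-hydroxy enone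
Conditions: NaBH4 (0.3 equiv), EtOH, −10 °C
Reagents that add atoms: none
Why: Chemoselective borohydride reduction: the saturated C1 ketone is more electrophilic than the vinylogous C7 carbonyl, and hydride should add anti to the angular methyl to give the equatorial 1β-alcohol (a centre erased in step 2).

Step 2
Reactants: 2 1β-hydroxy enone
Product: 3 Δ1-dienone
Conditions: Burgess reagent, PhMe, 80 °C
Reagents that add atoms: none
Why: Burgess dehydration (thermal syn-elimination of the sulfamate ester): C10 is quaternary, so only the C2 hydrogens are available and the C1=C2 olefin should form as a single regioisomer.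

Step 3
Reactants: 3 Δ1-dienone
Product: 6 1α,2α-epoxy-8α-hydroxy enone, via C7 trimethylsilyl dienol ether 4 (not isolated), via 8α-trimethylsilyloxy epoxy enone 5 (not isolated)
Conditions: LiN(iPr)2, Me3SiCl, THF, −78 °C; mCPBA (2.3 equiv), CH2Cl2, 0 °C; citric acid, MeOH
Reagents that add atoms: 3-chloroperoxybenzoic acid, OOC(=O)c1cccc(Cl)c1
Why: Kinetic α'-deprotonation and silylation give the cross-conjugated 2-silyloxydiene, and peracid should then oxidise its enol ether bond (Rubottom oxidation) and the isolated C1=C2 olefin (Prilezhaev epoxidation) on the α face, anti to the axial C10 methyl, setting C8 (α-OH) and C1/C2 (α-epoxide) while the electron-poor enone olefin is untouched.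

Step 4
Reactants: 6 1α,2α-epoxy-8α-hydroxy enone
Product: 7 8α-TBDPS ether
Conditions: tBuPh2SiCl, imidazole, DMF, rt
Reagents that add atoms: tert-butylchlorodiphenylsilane, CC(C)(C)[Si](Cl)(c1ccccc1)c1ccccc1
Why: Standard silylation of the only hydroxyl; the robust TBDPS group is the last silyl ether to be removed (step 23).

Step 5
Reactants: 7 8α-TBDPS ether
Product: 8 1α,2α-epoxy-5-ene-4,7-dione
Conditions: Pd(OH)2/C (cat.), tBuOOH, K2CO3 (cat.), CH2Cl2, 4 °C
Reagents that add atoms: tert-butyl hydroperoxide, CC(C)(C)OO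
Why: Allylic γ-oxidation of an α,β-enone to the 1,4-enedione (Corey–Yu oxidation): C4 is the only γ-methylene, and the epoxide and silyl ether are inert to the peroxy radical chain, which is why the benzylic NAP ether is introduced only afterwards.

Step 6
Reactants: 8 1α,2α-epoxy-5-ene-4,7-dione
Product: 9 1α-hydroxy-2β-NAP ether
Conditions: 2-naphthylmethanol (5 equiv), BF3·OEt2 (cat.), CH2Cl2, −20 → 0 °C
Reagents that add atoms: (naphthalen-2-yl)methanol, OCc1ccc2ccccc2c1
Why: Lewis acid-catalysed alcoholysis of the epoxide: C1 is neopentyl, so the alcohol should attack C2 from the β face with inversion (trans-diaxial Fürst–Plattner opening), setting C2 in the target configuration and leaving the 1α-hydroxyl for the leaving group.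

Step 7
Reactants: 9 1α-hydroxy-2β-NAP ether
Product: 10 1α-mesylate
Conditions: MsCl, Et3N, CH2Cl2, 0 °C
Reagents that add atoms: methanesulfonyl chloride, CS(=O)(=O)Cl
Why: Mesylation via sulfene tolerates the hindered axial neopentyl alcohol, and the mesylate can undergo neither E2 (no anti hydrogen) nor SN2 (neopentyl), so it should survive the next five steps.

Step 8
Reactants: 10 1α-mesylate
Product: 11 7β-hydroxy-5-en-4-one
Conditions: NaBH4 (1.0 equiv), CeCl3·7H2O, MeOH, −78 °C
Reagents that add atoms: none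
Why: Luche 1,2-reduction: CeCl3 suppresses conjugate reduction, the C7 carbonyl (activated by the α-silyloxy group, next to the unsubstituted olefin carbon) should react before the C4 carbonyl shielded by C10, and α-face hydride delivery gives the equatorial 7β-alcohol (a centre oxidised away in step 21).

Step 9
Reactants: 11 7β-hydroxy-5-en-4-one
Product: 12 7β-TBS ether
Conditions: tBuMe2SiOTf, 2,6-lutidine, CH2Cl2, −78 °C
Reagents that add atoms: tert-butyldimethylsilyl trifluoromethanesulfonate, CC(C)(C)[Si](C)(C)OS(=O)(=O)C(F)(F)F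
Why: Silyl triflate silylation of the only free hydroxyl, a hindered allylic alcohol, masks C7 until the butenolide stage.

Step 10
Reactants: 12 7β-TBS ether
Product: 13 4β-hydroxy-4α-methyl-5-ene
Conditions: MeLi, CeCl3, THF, −78 °C
Reagents that add atoms: methyllithium, [Li]C
Why: Organocerium 1,2-addition to the hindered enone without enolisation or attack on the mesylate: the β face of C4 is screened by the syn-axial C10 methyl and the axial 2β-ether, so methyl should enter from the α face and set C4 (β-OH, α-CH3, target configuration).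

Step 11
Reactants: 13 4β-hydroxy-4α-methyl-5-ene
Product: 14 cis-decalin 4β,5β,6β-triol 1α-mesylate
Conditions: OsO4 (1.05 equiv), TMEDA, CH2Cl2, −78 °C; then ethylenediamine, rt
Reagents that add atoms: osmium tetroxide, O=[Os](=O)(=O)=O
Why: Hydroxyl-directed dihydroxylation (Donohoe conditions): the axial allylic 4β-hydroxyl hydrogen-bonds to the OsO4·TMEDA complex and should steer it to the β face of C5=C6 while the axial C1 mesylate blocks the α face, setting C5 and C6 cis to the C10 methyl and creating the cis ring fusion.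

Step 12
Reactants: 14 cis-decalin 4β,5β,6β-triol 1α-mesylate
Product: 15 Grob precursor (6β-TES ether)
Conditions: Et3SiOTf (1.1 equiv), 2,6-lutidine, CH2Cl2, −78 °C
Reagents that add atoms: triethylsilyl trifluoromethanesulfonate, CC[Si](CC)(CC)OS(=O)(=O)C(F)(F)F
Why: Silylation of the single secondary hydroxyl (C6) should outpace the two tertiary hydroxyls, and the weak base does not ionise C5–OH, so fragmentation cannot start here.

Step 13
Reactants: 15 Grob precursor (6β-TES ether)
Product: 16 Z-cyclodec-1(10)-en-5-one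
Conditions: KOtBu (1.2 equiv), THF, 0 °C
Reagents that add atoms: none
Why: tert-Butoxide deprotonates the tertiary C5 hydroxyl, and because the oxygen lone pair, the C5–C10 bond and the equatorial C1–OMs bond are antiperiplanar, heterolysis is concerted: C5 becomes the ketone, the C1=C10 π bond forms and mesylate leaves (Grob fragmentation of a 1,3-diol monosulfonate, the classical decalin-to-cyclodecenone reaction). The ten-membered ring is not closed end to end but appears by scission of the bond shared by rings A and B, so no macrocyclisation entropy is paid. No stereocentre is created; the only new stereo-element is the olefin, whose geometry is fixed by the C2–C1–C10–C9 dihedral at the moment of cleavage. In the cis-fused chair–chair conformer with the mesylate, the C2 ether and the C4 hydroxyl equatorial on ring A, C2 is gauche to C9 and the Z olefin should result, whereas a trans-fused decalin would give E. That conformer is secured by the substitution pattern: the 7β- and 8α-silyl ethers are equatorial in it and axial in the ring-flipped form, which would also place three ring-A substituents syn-axial. Chemoselectivity rests on C7 being an ether (no retro-aldol), on the mesylate having no anti hydrogen, and on the C4 alkoxide lacking an antiperiplanar leaving group (it could reach C1 only through a ring-A boat).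

Step 14
Reactants: 16 Z-cyclodec-1(10)-en-5-one
Product: 17 4,5-anti diol
Conditions: Zn(BH4)2, Et2O, −30 °C
Reagents that add atoms: none
Why: Chelation-controlled hydride reduction of the α-hydroxy ketone (zinc bridging the C4 oxygen and the carbonyl, hydride arriving from the ring periphery) should give the 4,5-anti diol, the C5 configuration that epoxide closure with inversion requires.

Step 15
Reactants: 17 4,5-anti diol
Product: 19 trans-4,5-epoxide, via C5 mesylate 18 (not isolated)
Conditions: MsCl, Et3N, CH2Cl2, 0 °C; then K2CO3, MeOH, rt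
Reagents that add atoms: none
Why: Sulfene mesylation selects the secondary C5 hydroxyl over the tertiary C4 hydroxyl, and carbonate then triggers intramolecular Williamson displacement by the C4 alkoxide (3-exo-tet) with inversion at C5, giving the trans-epoxide with the target configuration at C4 and C5.

Step 16
Reactants: 19 trans-4,5-epoxide
Product: 20 6-hydroxy epoxide
Conditions: HF·pyridine, pyridine, THF, 0 °C
Reagents that add atoms: none
Why: Fluoride cleavage of silyl ethers in buffered HF·pyridine follows steric bulk, so the triethylsilyl ether at C6 should go while the TBS and TBDPS ethers and the epoxide remain.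

Step 17
Reactants: 21 methyl 2-(dimethoxyphosphoryl)acrylate
Product: 22 methyl 2-(dimethoxyphosphoryl)-3-(naphthalen-2-ylmethoxy)propanoate
Conditions: 2-naphthylmethanol, KOtBu (10 mol %), THF, 0 °C
Reagents that add atoms: (naphthalen-2-yl)methanol, OCc1ccc2ccccc2c1
Why: Base-catalysed oxa-Michael addition of the alcohol to the doubly activated vinylphosphonate; the new centre is racemic and is destroyed in step 22.

Step 18
Reactants: 22 methyl 2-(dimethoxyphosphoryl)-3-(naphthalen-2-ylmethoxy)propanoate
Product: 23 2-(dimethoxyphosphoryl)-3-(naphthalen-2-ylmethoxy)propanoic acid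
Conditions: LiOH (1.05 equiv), THF/H2O, 0 °C; then aq. HCl
Reagents that add atoms: lithium hydroxide, [Li+].[OH-]
Why: Saponification of the activated methyl carboxylate at 0 °C is faster than dealkylation at phosphorus, and the carboxylate formed is no longer prone to β-elimination of the naphthylmethoxide.

Step 19
Reactants: 20 6-hydroxy epoxide; 23 2-(dimethoxyphosphoryl)-3-(naphthalen-2-ylmethoxy)propanoic acid
Product: 24 C6 phosphonopropanoate ester
Conditions: EDC·HCl, DMAP, CH2Cl2, rt
Reagents that add atoms: none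
Why: Carbodiimide/DMAP (Steglich) esterification of the hindered C6 alcohol, which for α-phosphono acids can proceed through a reactive phosphonoketene; the two C11 epimers converge in step 22.

Step 20
Reactants: 24 C6 phosphonopropanoate ester
Product: 25 7-hydroxy phosphonate ester
Conditions: HF·pyridine, THF, rt
Reagents that add atoms: none
Why: The secondary TBS ether is cleaved by HF·pyridine far faster than the bulkier TBDPS ether, and the mildly acidic medium suppresses acyl migration from O6 to O7.

Step 21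
Reactants: 25 7-hydroxy phosphonate ester
Product: 26 7-keto phosphonate ester
Conditions: Dess–Martin periodinane, pyridine, CH2Cl2, 0 °C
Reagents that add atoms: none
Why: Dess–Martin oxidation of the secondary alcohol under buffered neutral conditions tolerated by the epoxide, the phosphonate and the trisubstituted olefin.

Step 22
Reactants: 26 7-keto phosphonate ester
Product: 27 butenolide
Conditions: LiCl, iPr2NEt, MeCN, rt
Reagents that add atoms: none
Why: Intramolecular Horner–Wadsworth–Emmons olefination under mild Masamune–Roush conditions: five-membered closure of the lithium-chelated phosphonate onto the C7 ketone should outrun β-elimination of the C13 ether and enolisation at C6 or C8, giving the C7=C11 butenolide.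

Step 23
Reactants: 27 butenolide
Product: 28 8α-hydroxy butenolide
Conditions: Bu4NF, AcOH, THF, rt
Reagents that add atoms: none
Why: Fluoride desilylation of the TBDPS ether, buffered with acetic acid so that the base-sensitive butenolide and epoxide do not meet free alkoxide.

Step 24
Reactants: 28 8α-hydroxy butenolide
Product: 29 8β-methacrylate
Conditions: methacrylic acid, PPh3, DIAD, PhMe, 0 °C
Reagents that add atoms: methacrylic acid, C=C(C)C(=O)O
Why: Mitsunobu esterification: SN2 displacement of the oxyphosphonium at allylic C8 by methacrylate with inversion converts the 8α-alcohol into the 8β-ester of the target.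

Step 25
Reactants: 29 8β-methacrylate
Product: 30 2,13-diol
Conditions: DDQ, CH2Cl2/pH 7 buffer, 0 °C → rt
Reagents that add atoms: none
Why: Oxidative cleavage of both 2-naphthylmethyl ethers by DDQ (hydride abstraction at the arylmethyl position, then hydrolysis) under neutral conditions that spare the epoxide, the olefins and the esters.

Step 26
Reactants: 30 2,13-diol
Product: 31 target CNP0268364.3
Conditions: Ac2O, pyridine, DMAP (cat.), CH2Cl2, 0 °C
Reagents that add atoms: acetic anhydride, CC(=O)OC(C)=O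
Why: DMAP-catalysed acetylation of the secondary allylic C2 and primary C13 hydroxyls completes the target.

**Compound list**

1 | (S)-Wieland–Miescher ketone, (S)-8a-methyl-3,4,8,8a-tetrahydronaphthalene-1,6(2H,7H)-dione | C[C@]12CCC(=O)C=C1CCCC2=O | starting material
2 | 1β-hydroxy enone, (4aS,5S)-5-hydroxy-4a-methyl-4,4a,5,6,7,8-hexahydronaphthalen-2(3H)-one | C1C[C@]2(C)[C@@H](O)CCCC2=CC1=O | intermediate
3 | Δ1-dienone: C1=C2 olefin, C5=C6–C7=O enone | C1C[C@]2(C)C=CCCC2=CC1=O | intermediate
4 | C7 trimethylsilyl dienol ether of 3 (C5=C6, C7=C8) | C[Si](C)(C)OC1=CC[C@]2(C)C=CCCC2=C1 | intermediate (not isolated)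
5 | 8α-trimethylsilyloxy 1α,2α-epoxy enone | C[Si](C)(C)O[C@@H]1C[C@]2(C)[C@@H]3O[C@@H]3CCC2=CC1=O | intermediate (not isolated)
6 | 1α,2α-epoxy-8α-hydroxy-5-en-7-one | O[C@@H]1C[C@]2(C)[C@@H]3O[C@@H]3CCC2=CC1=O | intermediate
7 | 8α-TBDPS ether of 6 | CC(C)(C)[Si](c5ccccc5)(c6ccccc6)O[C@@H]1C[C@]2(C)[C@@H]3O[C@@H]3CCC2=CC1=O | intermediate
8 | 1α,2α-epoxy-8α-OTBDPS-5-ene-4,7-dione | CC(C)(C)[Si](c5ccccc5)(c6ccccc6)O[C@@H]1C[C@]2(C)[C@@H]3O[C@@H]3CC(=O)C2=CC1=O | intermediate
9 | 1α-hydroxy-2β-ONAP-8α-OTBDPS-5-ene-4,7-dione | CC(C)(C)[Si](c5ccccc5)(c6ccccc6)O[C@@H]1C[C@]2(C)[C@H](O)[C@@H](OCc3ccc4ccccc4c3)CC(=O)C2=CC1=O | intermediate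
10 | 1α-mesylate of 9 | CC(C)(C)[Si](c5ccccc5)(c6ccccc6)O[C@@H]1C[C@]2(C)[C@H](OS(C)(=O)=O)[C@@H](OCc3ccc4ccccc4c3)CC(=O)C2=CC1=O | intermediate
11 | 7β-hydroxy-5-en-4-one (1α-OMs, 2β-ONAP, 8α-OTBDPS) | CC(C)(C)[Si](c5ccccc5)(c6ccccc6)O[C@@H]1C[C@]2(C)[C@H](OS(C)(=O)=O)[C@@H](OCc3ccc4ccccc4c3)CC(=O)C2=C[C@H]1O | intermediate
12 | 7β-TBS ether of 11 | CC(C)(C)[Si](c5ccccc5)(c6ccccc6)O[C@@H]1C[C@]2(C)[C@H](OS(C)(=O)=O)[C@@H](OCc3ccc4ccccc4c3)CC(=O)C2=C[C@H]1O[Si](C)(C)C(C)(C)C | intermediate
13 | 4β-hydroxy-4α-methyl-5-ene (tertiary allylic alcohol) | CC(C)(C)[Si](c5ccccc5)(c6ccccc6)O[C@@H]1C[C@]2(C)[C@H](OS(C)(=O)=O)[C@@H](OCc3ccc4ccccc4c3)C[C@@](C)(O)C2=C[C@H]1O[Si](C)(C)C(C)(C)C | intermediate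
14 | cis-decalin 4β,5β,6β-triol 1α-mesylate (2β-ONAP, 7β-OTBS, 8α-OTBDPS) | CC(C)(C)[Si](c5ccccc5)(c6ccccc6)O[C@@H]1C[C@]2(C)[C@H](OS(C)(=O)=O)[C@@H](OCc3ccc4ccccc4c3)C[C@@](C)(O)[C@]2(O)[C@@H](O)[C@H]1O[Si](C)(C)C(C)(C)C | intermediate
15 | Grob precursor: cis-decalin 5β-ol 1α-mesylate, 4β-OH/4α-CH3, 2β-ONAP, 6β-OTES, 7β-OTBS, 8α-OTBDPS | CC(C)(C)[Si](c5ccccc5)(c6ccccc6)O[C@@H]1C[C@]2(C)[C@H](OS(C)(=O)=O)[C@@H](OCc3ccc4ccccc4c3)C[C@@](C)(O)[C@]2(O)[C@@H](O[Si](CC)(CC)CC)[C@H]1O[Si](C)(C)C(C)(C)C | intermediate
16 | Z-cyclodec-1(10)-en-5-one: 4-OH, 2-ONAP, 6-OTES, 7-OTBS, 8-OTBDPS | CC(C)(C)[Si](c5ccccc5)(c6ccccc6)O[C@@H]1C/C(C)=C\[C@@H](OCc3ccc4ccccc4c3)C[C@@](C)(O)C(=O)[C@@H](O[Si](CC)(CC)CC)[C@H]1O[Si](C)(C)C(C)(C)C | intermediate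
17 | 4,5-anti diol (C5 carbinol) | CC(C)(C)[Si](c5ccccc5)(c6ccccc6)O[C@@H]1C/C(C)=C\[C@@H](OCc3ccc4ccccc4c3)C[C@@](C)(O)[C@@H](O)[C@@H](O[Si](CC)(CC)CC)[C@H]1O[Si](C)(C)C(C)(C)C | intermediate
18 | C5 mesylate of 17 | CC(C)(C)[Si](c5ccccc5)(c6ccccc6)O[C@@H]1C/C(C)=C\[C@@H](OCc3ccc4ccccc4c3)C[C@@](C)(O)[C@@H](OS(C)(=O)=O)[C@@H](O[Si](CC)(CC)CC)[C@H]1O[Si](C)(C)C(C)(C)C | intermediate (not isolated)
19 | trans-4,5-epoxide (6-OTES, 7-OTBS, 8-OTBDPS, 2-ONAP) | CC(C)(C)[Si](c5ccccc5)(c6ccccc6)O[C@@H]1C/C(C)=C\[C@@H](OCc3ccc4ccccc4c3)C[C@@]2(C)O[C@@H]2[C@@H](O[Si](CC)(CC)CC)[C@H]1O[Si](C)(C)C(C)(C)C | intermediate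
20 | 6-hydroxy epoxide | CC(C)(C)[Si](c5ccccc5)(c6ccccc6)O[C@@H]1C/C(C)=C\[C@@H](OCc3ccc4ccccc4c3)C[C@@]2(C)O[C@@H]2[C@@H](O)[C@H]1O[Si](C)(C)C(C)(C)C | intermediate
21 | methyl 2-(dimethoxyphosphoryl)acrylate | C=C(C(=O)OC)P(=O)(OC)OC | starting material
22 | methyl 2-(dimethoxyphosphoryl)-3-(naphthalen-2-ylmethoxy)propanoate (racemic) | COC(=O)C(COCc1ccc2ccccc2c1)P(=O)(OC)OC | intermediate
23 | 2-(dimethoxyphosphoryl)-3-(naphthalen-2-ylmethoxy)propanoic acid (racemic) | OC(=O)C(COCc1ccc2ccccc2c1)P(=O)(OC)OC | intermediate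
24 | C6 phosphonopropanoate ester (two C11 epimers) | CC(C)(C)[Si](c5ccccc5)(c6ccccc6)O[C@@H]1C/C(C)=C\[C@@H](OCc3ccc4ccccc4c3)C[C@@]2(C)O[C@@H]2[C@@H](OC(=O)C(COCc7ccc8ccccc8c7)P(=O)(OC)OC)[C@H]1O[Si](C)(C)C(C)(C)C | intermediate
25 | 7-hydroxy phosphonate ester | CC(C)(C)[Si](c5ccccc5)(c6ccccc6)O[C@@H]1C/C(C)=C\[C@@H](OCc3ccc4ccccc4c3)C[C@@]2(C)O[C@@H]2[C@@H](OC(=O)C(COCc7ccc8ccccc8c7)P(=O)(OC)OC)[C@H]1O | intermediate
26 | 7-keto phosphonate ester | CC(C)(C)[Si](c5ccccc5)(c6ccccc6)O[C@@H]1C/C(C)=C\[C@@H](OCc3ccc4ccccc4c3)C[C@@]2(C)O[C@@H]2[C@@H](OC(=O)C(COCc7ccc8ccccc8c7)P(=O)(OC)OC)C1=O | intermediate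
27 | butenolide (8α-OTBDPS, 2-ONAP, 13-ONAP) | CC(C)(C)[Si](c5ccccc5)(c6ccccc6)O[C@@H]1C/C(C)=C\[C@@H](OCc3ccc4ccccc4c3)C[C@@]2(C)O[C@@H]2[C@H]2OC(=O)C(COCc7ccc8ccccc8c7)=C12 | intermediate
28 | 8α-hydroxy butenolide | O[C@@H]1C/C(C)=C\[C@@H](OCc3ccc4ccccc4c3)C[C@@]2(C)O[C@@H]2[C@H]2OC(=O)C(COCc7ccc8ccccc8c7)=C12 | intermediate
29 | 8β-methacrylate (2-ONAP, 13-ONAP) | C=C(C)C(=O)O[C@H]1C/C(C)=C\[C@@H](OCc3ccc4ccccc4c3)C[C@@]2(C)O[C@@H]2[C@H]2OC(=O)C(COCc7ccc8ccccc8c7)=C12 | intermediate
30 | 2,13-diol | C=C(C)C(=O)O[C@H]1C/C(C)=C\[C@@H](O)C[C@@]2(C)O[C@@H]2[C@H]2OC(=O)C(CO)=C12 | intermediate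
31 | CNP0268364.3 | C=C(C)C(=O)O[C@H]1C/C(C)=C\[C@@H](OC(C)=O)C[C@@]2(C)O[C@@H]2[C@H]2OC(=O)C(COC(C)=O)=C12 | target

**Totals and risks**

Total step count: 26. Longest linear sequence: 24 steps (steps 1–16 and 19–26); steps 17–18 make the phosphonate acid 23.

The three steps most likely to fail, in order:

Step 11 (directed dihydroxylation). The process at risk is slow osmylation of a trisubstituted olefin flanked by two quaternary carbons, or delivery of osmium to the α face. The fallback sets out from 11 and comes back at 14. Methyl addition (MeLi/CeCl3, one extra equivalent) is carried out on the free 7β-alcohol to give the 4β,7β-diol F1. Its olefin is flanked by two β hydroxyls and no bulky 7-silyl ether, so OsO4/TMEDA is doubly directed and should give the 4β,5β,6β,7β-tetraol F2. Silylation with tBuMe2SiOTf (1 equiv), 2,6-lutidine at −78 °C then takes the less hindered secondary hydroxyl at C7 and rejoins the route at 14.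

Step 24 (Mitsunobu inversion). The process at risk is elimination of the activated C8 oxygen towards C9, or ionisation to an allyl cation with loss of stereospecificity. The fallback sets out from 28 and comes back at 29. Dess–Martin oxidation gives the 8-ketone F3. Reagent-controlled reduction with an oxazaborolidine (CBS) catalyst and BH3·SMe2, using the catalyst enantiomer that delivers hydride to the α face, gives the 8β-alcohol F4. Acylation with methacrylic anhydride/DMAP then gives 29 without any substitution at C8.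

Step 2 (Burgess dehydration). The process at risk is ionisation of the neopentyl sulfamate with 1,2-shift of a C10 substituent, or failure of a C2 hydrogen to reach syn-periplanar alignment. The fallback sets out from 1 and comes back at 3. The enone carbonyl is masked selectively as the C7 dithiolane F5 (ethane-1,2-dithiol, TsOH, AcOH). The remaining C1 ketone is converted into the tosylhydrazone F6 (TsNHNH2, MeOH). A Shapiro reaction (nBuLi, TMEDA, THF, −78 → 0 °C; H2O) gives the Δ1 olefin dithiolane F7 without any cationic intermediate. Alkylative dethioketalisation (MeI, CaCO3, aqueous MeCN) regenerates the enone and gives 3.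

**Further compounds**

F1 | step 11 | 4β,7β-diol (4α-methyl-5-ene, 1α-OMs, 2β-ONAP, 8α-OTBDPS) | CC(C)(C)[Si](c5ccccc5)(c6ccccc6)O[C@@H]1C[C@]2(C)[C@H](OS(C)(=O)=O)[C@@H](OCc3ccc4ccccc4c3)C[C@@](C)(O)C2=C[C@H]1O
F2 | step 11 | 4β,5β,6β,7β-tetraol | CC(C)(C)[Si](c5ccccc5)(c6ccccc6)O[C@@H]1C[C@]2(C)[C@H](OS(C)(=O)=O)[C@@H](OCc3ccc4ccccc4c3)C[C@@](C)(O)[C@]2(O)[C@@H](O)[C@H]1O
F3 | step 24 | 8-keto butenolide | O=C1C/C(C)=C\[C@@H](OCc3ccc4ccccc4c3)C[C@@]2(C)O[C@@H]2[C@H]2OC(=O)C(COCc7ccc8ccccc8c7)=C12
F4 | step 24 | 8β-hydroxy butenolide | O[C@H]1C/C(C)=C\[C@@H](OCc3ccc4ccccc4c3)C[C@@]2(C)O[C@@H]2[C@H]2OC(=O)C(COCc7ccc8ccccc8c7)=C12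
F5 | step 2 | C7 dithiolane of 1 | C1C[C@]2(C)C(=O)CCCC2=CC13SCCS3
F6 | step 2 | C1 tosylhydrazone of F5 | C1C[C@]2(C)C(=NNS(=O)(=O)c4ccc(C)cc4)CCCC2=CC13SCCS3
F7 | step 2 | Δ1 olefin C7 dithiolane | C1C[C@]2(C)C=CCCC2=CC13SCCS3
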